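The route rests on opening ring C at its carbonyl. C4 is bonded only to its oxygen, to C4a of ring A and to C3, so it can be delivered as carbon monoxide. Ring A is symmetric about the C4a···C7 axis, so the oxygens that become O1 and the C5 oxygen are identical. One palladium-catalysed coupling of an aryl iodide, CO and an arylacetylene therefore forges C4a–C4, C4–C3 and O1–C2 and closes ring C. The precursor is 2,4-dimethoxyphloroglucinol iodinated at its single CH and triply acetylated, the iodine lying between two equivalent acetoxy groups; its partner is 3,4,5-trimethoxyphenylacetylene. Acetate methanolysis then ends the route.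

Key step: step 6

Remark: the target and all intermediates are achiral; the only stereo-element on the way is the double-bond geometry of the transient enaminone 11, which has no bearing on the product.
Remark: material from step 6 that has lost one or both remaining acetyl groups to the amine is not separated, because step 7 converts it into the same product.
Remark: alkyne 8 is also a catalog compound; step 5 only ties it to the cheaper aldehyde 7.

Step 1
Reactants: 1 1,3,5-tris(benzyloxy)benzene
Product: 2 1,3,5-tris(benzyloxy)-2,4-dibromobenzene
Conditions: NBS (2.05 equiv), CH2Cl2, 0 °C to rt, dark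
Reagents that add atoms: N-bromosuccinimide, O=C1CCC(=O)N1Br
Why: Electrophilic aromatic bromination; every ring CH of 1 is ortho/para to three alkoxy groups, and the third bromination is clearly slower for steric and electronic reasons, so two equivalents of NBS should stop at the dibromide.

Step 2
Reactants: 2 1,3,5-tris(benzyloxy)-2,4-dibromobenzene
Product: 3 1,3,5-tris(benzyloxy)-2,4-dimethoxybenzene
Conditions: NaOMe (25% in MeOH, 6 equiv), CuBr (20 mol%), DMF, 110 °C, argon
Reagents that add atoms: sodium methoxide, [Na+].[O-]C
Why: Copper-catalysed Ullmann-type methoxylation of aryl bromides is an established way to convert bromides flanked by two alkoxy groups into methyl ethers, and benzyl ethers are inert to methoxide.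

Step 3
Reactants: 3 1,3,5-tris(benzyloxy)-2,4-dimethoxybenzene
Product: 4 2,4-dimethoxybenzene-1,3,5-triol
Conditions: H2 (1 atm), 10% Pd/C, EtOAc–MeOH, rt; filtration under argon
Reagents that add atoms: none
Why: Catalytic hydrogenolysis of benzyl aryl ethers over palladium leaves the methyl ethers untouched; the air-sensitive triol is filtered under argon and used at once.

Step 4
Reactants: 4 2,4-dimethoxybenzene-1,3,5-triol
Product: 6 2-iodo-4,6-dimethoxybenzene-1,3,5-triyl triacetate, via iodotriol 5 (not isolated)
Conditions: NIS (1.0 equiv), MeCN, −20 to 0 °C, dark, argon; then pyridine, Ac2O (5 equiv), DMAP (cat.), 0 °C to rt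
Reagents that add atoms: N-iodosuccinimide, O=C1CCC(=O)N1I; acetic anhydride, CC(=O)OC(C)=O
Why: Electrophilic aromatic iodination at the only ring CH, which is ortho/para to all three hydroxyls, gives succinimide instead of HI (no acid-driven deiodination), and DMAP-catalysed O-acetylation in the same flask avoids isolating the oxidation-prone iodotriol.

Step 5
Reactants: 7 3,4,5-trimethoxybenzaldehyde
Product: 8 5-ethynyl-1,2,3-trimethoxybenzene
Conditions: dimethyl (1-diazo-2-oxopropyl)phosphonate (1.2 equiv), K2CO3 (2 equiv), MeOH, rt
Reagents that add atoms: dimethyl (1-diazo-2-oxopropyl)phosphonate, COP(=O)(OC)C(=[N+]=[N-])C(C)=O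
Why: Seyferth–Gilbert homologation in the Ohira–Bestmann variant, in which methanolysis of the acetyl group releases the diazomethylphosphonate anion that converts a non-enolisable aryl aldehyde into the terminal alkyne under mild base.

Step 6
Reactants: 6 2-iodo-4,6-dimethoxybenzene-1,3,5-triyl triacetate; 8 5-ethynyl-1,2,3-trimethoxybenzene (1.5 equiv); 9 carbon monoxide
Product: 12 5,7-diacetoxy-6,8-dimethoxy-2-(3,4,5-trimethoxyphenyl)-4H-chromen-4-one, via ynone triacetate 10 (not isolated), via enaminone 11 (not isolated)
Conditions: PdCl2(PPh3)2 (5 mol%), dppp (5 mol%), thiourea (5 mol%), Et2NH, DBU (1.5 equiv), CO (1 atm, balloon), 40 °C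
Reagents that add atoms: none
Why: Zerovalent palladium, formed in the flask from PdCl2(PPh3)2, inserts into the C–I bond of 6, CO insertion gives an aroylpalladium iodide, and coupling with the amine-deprotonated alkyne 8 releases ynone 10 (bonds C4a–C4 and C4–C3). Diethylamine then adds to the triple bond and removes one of the two acetyl groups ortho to the new ketone, giving enaminone 11, whose phenoxide attacks C2 and expels diethylamine to form O1–C2. The closest known reaction type is the palladium-catalysed carbonylative annulation of ortho-iodophenol acetates with terminal alkynes to flavones. Ring C closes by 6-endo-trig conjugate addition–elimination on 11, a net 6-endo-dig closure on the ynone, and no stereocenter is formed. The step needs carbonylative coupling instead of direct alkynylation, secured by the CO atmosphere, the absence of a copper co-catalyst and the ready CO insertion of an electron-rich arylpalladium, and it needs flavone instead of aurone closure, secured by the secondary amine through the enaminone. No regiochemical choice arises because the two acetoxy groups flanking iodine in 6 are related by symmetry, and each acetate sits between two ortho substituents, which slows aminolysis before the ketone is in place.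

Step 7
Reactants: 12 5,7-diacetoxy-6,8-dimethoxy-2-(3,4,5-trimethoxyphenyl)-4H-chromen-4-one
Product: 13 5,7-dihydroxy-6,8-dimethoxy-2-(3,4,5-trimethoxyphenyl)-4H-chromen-4-one
Conditions: K2CO3 (3 equiv), MeOH, rt; then 1 M HCl to pH 4
Reagents that add atoms: none
Why: Base-mediated transesterification of the two aryl acetates by methanol (Zemplén-type methanolysis) is fast for phenolic esters, leaves the methyl ethers and the pyranone intact, and also collects any material that lost acetyl groups in step 6.

Compound list
1 | 1,3,5-tris(benzyloxy)benzene | c1ccc(COc2cc(OCc3ccccc3)cc(OCc3ccccc3)c2)cc1 | starting material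
2 | 1,3,5-tris(benzyloxy)-2,4-dibromobenzene | Brc1c(OCc2ccccc2)cc(OCc2ccccc2)c(Br)c1OCc1ccccc1 | intermediate
3 | 1,3,5-tris(benzyloxy)-2,4-dimethoxybenzene | COc1c(OCc2ccccc2)cc(OCc2ccccc2)c(OC)c1OCc1ccccc1 | intermediate
4 | 2,4-dimethoxybenzene-1,3,5-triol | COc1c(O)cc(O)c(OC)c1O | intermediate
5 | 2-iodo-4,6-dimethoxybenzene-1,3,5-triol | COc1c(O)c(I)c(O)c(OC)c1O | intermediate
6 | 2-iodo-4,6-dimethoxybenzene-1,3,5-triyl triacetate | CC(=O)Oc1c(I)c(OC(C)=O)c(OC)c(OC(C)=O)c1OC | intermediate
7 | 3,4,5-trimethoxybenzaldehyde | COc1cc(C=O)cc(OC)c1OC | starting material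
8 | 5-ethynyl-1,2,3-trimethoxybenzene | C#Cc1cc(OC)c(OC)c(OC)c1 | intermediate
9 | carbon monoxide | [C-]#[O+] | starting material
10 | 1-(2,4,6-triacetoxy-3,5-dimethoxyphenyl)-3-(3,4,5-trimethoxyphenyl)prop-2-yn-1-one | COc1cc(C#CC(=O)c2c(OC(C)=O)c(OC)c(OC(C)=O)c(OC)c2OC(C)=O)cc(OC)c1OC | intermediate
11 | (2E)-3-(diethylamino)-1-(2,4-diacetoxy-6-hydroxy-3,5-dimethoxyphenyl)-3-(3,4,5-trimethoxyphenyl)prop-2-en-1-one | CCN(CC)/C(=C/C(=O)c1c(O)c(OC)c(OC(C)=O)c(OC)c1OC(C)=O)c1cc(OC)c(OC)c(OC)c1 | intermediate
12 | 5,7-diacetoxy-6,8-dimethoxy-2-(3,4,5-trimethoxyphenyl)-4H-chromen-4-one | COc1cc(-c2cc(=O)c3c(OC(C)=O)c(OC)c(OC(C)=O)c(OC)c3o2)cc(OC)c1OC | intermediate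
13 | 5,7-dihydroxy-6,8-dimethoxy-2-(3,4,5-trimethoxyphenyl)-4H-chromen-4-one | COc1cc(-c2cc(=O)c3c(O)c(OC)c(O)c(OC)c3o2)cc(OC)c1OC | target

Total step count: 7. Longest linear sequence: 6 (steps 1, 2, 3, 4, 6, 7).

Steps most likely to fail

1. Step 6. The acetates may be lost to the amine before palladium has inserted, leaving an electron-rich iodophenoxide that reacts slowly and loses iodine by protodehalogenation. The aroylpalladium intermediate may also be intercepted by diethylamine (amide formation), or the coupling may proceed without CO uptake. The fallback gives up the carbonylation and builds C4 from an acetyl group. It sets out from 4 and comes back at 13. Friedel–Crafts C-acetylation of 4 (AcOH, BF3·OEt2, 80 °C) at its single free ring position should give 1-(2,4,6-trihydroxy-3,5-dimethoxyphenyl)ethan-1-one F1. Excess LiN(SiMe3)2 in THF at −78 °C turns F1 into its polyanion, whose enolate carbon is aroylated by 3,4,5-trimethoxybenzoyl chloride to give 1-(2,4,6-trihydroxy-3,5-dimethoxyphenyl)-3-(3,4,5-trimethoxyphenyl)propane-1,3-dione F2. Cyclodehydration of F2 (H2SO4, AcOH, 95 °C) should give 13 directly, since either ortho hydroxyl leads to the same flavone.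

2. Step 4. The iodinating agent or air may oxidise the very electron-rich triol to a quinone in competition with C-iodination, and iodine may be lost again before acetylation. The fallback installs iodine while the hydroxyls are still benzylated. It sets out from 3 and comes back at 6. NIS with catalytic CF3CO2H in MeCN should iodinate the one free position of 3 to give 1,3,5-tris(benzyloxy)-2-iodo-4,6-dimethoxybenzene F3. BCl3 with pentamethylbenzene in CH2Cl2 at −78 °C then removes the three benzyl groups without hydrogenolysis of the C–I bond and, at this temperature, without cleaving the methyl ethers. After a methanol quench and evaporation, the resulting iodotriol 5 is acetylated as in step 4 (Ac2O, pyridine, DMAP) to give 6.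

3. Step 2. Hydrodebromination and incomplete exchange may occur at the two positions that are each flanked by two benzyloxy groups. The fallback brings in the oxygen through boron. It sets out from 2 and comes back at 3. Double Miyaura borylation of 2 (B2pin2, Pd(OAc)2, SPhos, KOAc, dioxane, 100 °C) should give 2,2'-[2,4,6-tris(benzyloxy)-1,3-phenylene]bis(4,4,5,5-tetramethyl-1,3,2-dioxaborolane) F4. Oxidation (H2O2, NaOH, THF–H2O, 0 °C) gives 2,4,6-tris(benzyloxy)benzene-1,3-diol F5, and O-methylation (MeI, K2CO3, acetone, 50 °C) gives 3.

Further compounds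
F1 | step 6 | 1-(2,4,6-trihydroxy-3,5-dimethoxyphenyl)ethan-1-one | CC(=O)c1c(O)c(OC)c(O)c(OC)c1O
F2 | step 6 | 1-(2,4,6-trihydroxy-3,5-dimethoxyphenyl)-3-(3,4,5-trimethoxyphenyl)propane-1,3-dione | COc1cc(C(=O)CC(=O)c2c(O)c(OC)c(O)c(OC)c2O)cc(OC)c1OC
F3 | step 4 | 1,3,5-tris(benzyloxy)-2-iodo-4,6-dimethoxybenzene | COc1c(OCc2ccccc2)c(I)c(OCc2ccccc2)c(OC)c1OCc1ccccc1
F4 | step 2 | 2,2'-[2,4,6-tris(benzyloxy)-1,3-phenylene]bis(4,4,5,5-tetramethyl-1,3,2-dioxaborolane) | CC1(C)OB(OC1(C)C)c1c(OCc2ccccc2)cc(OCc2ccccc2)c(B2OC(C)(C)C(C)(C)O2)c1OCc1ccccc1
F5 | step 2 | 2,4,6-tris(benzyloxy)benzene-1,3-diol | Oc1c(OCc2ccccc2)cc(OCc2ccccc2)c(O)c1OCc1ccccc1
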